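(All runs come from a simulation on assumed constants; scatter was added.)

**The clock.** If Jy comes back after each turnover, cJy stays at its charge, and a slow loss of Ej that is first order in Jy is pseudo-first-order, with a rate constant proportional to cJy. The midnight run allows this: by 8.00 h it has lost 5.61 times its charged Jy in Ej. So I carry the acid dose, cJy multiplied by time, which for the new flask is 1.44 M·h.

| flask | Ej | Jy | remark | time |
|---|---|---|---|---|
| midnight | 0.20 M | 0.028 M | run made earlier |  |
| summer | 0.20 M | 0.044 M | run made earlier |  |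
| flask | 0.20 M | 0.0200 M |  | 3.0 d |

| run | time / h | Ej / % | Qi / % |
|---|---|---|---|
| midnight | 8.00 | 21.4 | 17.6 |
| midnight | 15.0 | 19.7 | 18.3 |
| midnight | 20.0 | 18.3 | 17.7 |
| midnight | 30.0 | 14.6 | 16.3 |
| midnight | 40.0 | 11.0 | 15.6 |
| summer | 3.00 | 30.1 | 15.4 |
| summer | 6.00 | 21.0 | 19.1 |
| summer | 10.0 | 19.0 | 22.0 |
| summer | 15.0 | 12.8 | 23.5 |
| summer | 25.0 | 12.1 | 20.2 |
| summer | 40.0 | 9.6 | 14.9 |

(each reading ± 1 percentage point)

- Jy is the free proton; pH is minus the decimal logarithm of its molar concentration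
- what has gone from Ej into another species counts as reacted, even if it can come back

* part of the Ej that has reacted at 3.0 d
* pH of the solution at 3.0 d

**The ladder.** On the first rung, within hours, Ej drops: the midnight run stands at 21.4% at 8.00 h, yet Ej plus Qi make 39.0%, so unseen species hold the rest. On the next rung, Ej creeps down along the dose: the summer run reads 21.0% at 0.264 M·h, and the midnight run 21.4% at 0.224 M·h. On the last rung, Qi itself is consumed: the summer run reads 23.5% at 15.0 h, then 14.9% at 40.0 h.

**My reckoning.** The flask's dose lies between the last midnight reading, 1.12 M·h, and the last summer reading, 1.76 M·h. I therefore take the mean of their Ej, 10.3%, as the Ej left in the flask, and expect the pH of the charged Jy.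

**The forecast.** It says 90% (86% to 93%) and pH 1.7 (1.62 to 1.8). Its ground: “Plotting Ej against [Jy]·t roughly merges the runs”.

**The result.** The flask gives 90.7% reacted and pH 1.70, with Jy at 100% of its own charge.

    Ej → Dz (k = 8.73 × 10⁻⁷ min⁻¹)
    Ej → Wy + Qi (k = 8.33 × 10⁻⁵ min⁻¹)
    Ej ⇌ Yx (K = 2.40, k = 0.00770 min⁻¹)
    Wy + Qi → Lx (k = 0.0310 L mol⁻¹ min⁻¹)
    Ej + Jy → Wy + Jy + Qi (k = 0.0389 L mol⁻¹ min⁻¹)
    Wy ⇌ Dw + Jy, settled at all times (K = 2.50 × 10⁻⁷ M)

At its dose of 1.44 M·h, the flask holds 9.33% Ej. Read at 20 h, the same recipe has a dose of 0.400 M·h, close to the 0.420 M·h of the midnight reading of 19.7%, and it holds 20% Ej.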